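The easiest thing to read from a falling curve is its last slope, and the choice of what to do at 4.0 min starts there.

| setting | grey | flask |
|---|---|---|
| substrate | 0.061 M | 0.061 M |
| remark | the very flask that is asked about, followed so far |  |
| time |  | 4.0 min |

grey run (percent of the substrate charged)

| time / min | target / % |
|---|---|
| 0.200 | 6.6 |
| 0.333 | 9.9 |
| 0.667 | 14.2 |
| 1.33 | 15.8 |
| 2.50 | 14.5 |

(scatter of a reading: 0.5 percentage points)

- maple: at 4.0 min add substrate, 50.0% of the amount charged, then wait 2.0 min
- elm: at 4.0 min take out 90% of the target then present, then wait 2.0 min
- ash: change nothing and wait 2.0 min more

- target, in percent of the substrate first charged, at 4.0 min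
- what to do for the largest gain in target; "none" if nothing gains more than 2 percentage points (maple / elm / ash / none)
- target present, with what was taken out counted in, in percent of the substrate first charged, after elm
- target present, with what was taken out counted in, in percent of the substrate first charged, after ash

- removed target is counted in
- additions bring no volume worth counting

1. Let y(t) be target in percent of the substrate charged. If target falls as dy/dt = −λy, then y(t) = y(s)·exp(−λ(t−s)), with s an earlier time on the sag.

2. The last two grey readings give the sag constant λ, the apparent first-order rate of target's fall past its peak: 0.0734 /min. Two readings with their scatter leave it loose, by about 0.0417 /min.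

3. Carried from the last reading, this reckoning puts target at 13.0% at 4.0 min and 11.2% after ash. Ash therefore loses 1.8 percentage points and drops out of the decision.

4. Early target, taken per unit of the peak reading, fills at 2.09 /min, far faster than it sags. So the sag is too slow to have ended the rise.

5. Either target is being undone, and elm then brings a refill, or the feed went elsewhere, and maple then looks better. The grey readings leave both open. The choice here, as a judgement, is elm.

The forecast gives 12.6% at 4.0 min, 10.4% after ash and 20% after elm, and names elm, reading the plateau as “a rapid equilibrium”.

The flask gives 12.5%, 10.4% after ash and 20.3% after elm. Elm gains 7.7 points, more than maple's 3.8 points or ash's −2.1 points.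

    substrate ⇌ intermediate (K = 0.330, k = 0.0710 /s)
    substrate ⇌ dormant form (K = 0.490, k = 0.0750 /s)
    substrate + target → side product (k = 0.250 /M/s)
    intermediate ⇌ target (K = 1.50, k = 0.0490 /s)
    substrate → decomposition product (k = 2.10 × 10⁻⁴ /s)

From 12.5%, λ gives 10.8% after ash, against the flask's 10.4%. Without the undoing of intermediate into substrate, target in this flask stands at 55.5% at 4.0 min instead of 12.5%, so that undoing is a part of what holds target down. For the same flask left unchanged and read at 10 min, λ carried from 12.5% gives 8.05%; the computed result there is 7.79%.

The runs come from a simulation with made-up constants; the scatter is artificial.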